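**Assumptions (one line each)**
- The Cu-catalysed conjugate-addition ligand enantiomer is chosen to give the (S)-enol ether 6, which fixes C8a as R in the target numbering.
- The Me2AlCl-chelated carbonyl-ene closure is expected to give the C4 epimer (4-epi-jaeschkeanadiol), so the ester is installed by Mitsunobu inversion. If the 4S alcohol forms directly, 4-acetoxybenzoyl chloride/pyridine replaces that step.

## Retrosynthetic overview
1. Ferutinine is the p-hydroxybenzoate of jaeschkeanadiol (C4-OH). Disconnect the ester by Mitsunobu inversion of 4-epi-jaeschkeanadiol (13).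
2. Key step: close the seven-membered ring at C4–C5 by a Lewis-acid intramolecular carbonyl-ene (Prins-type) reaction. The C4 aldehyde on C3a attacks a homoprenyl (1,1-disubstituted alkene) side chain on C8a. This forms the ring, the C4 carbinol and the C6=C7 olefin together.
3. The tertiary iPr carbinol comes from organocerium addition to a cyclopentanone, anti to the C3a substituent.
4. The C3a aldehyde (as dimethyl acetal) and the C8a quaternary centre come from Cu-catalysed asymmetric conjugate addition of homoprenyl-MgBr to 3-methylcyclopentenone. The regiodefined enolate is trapped as a silyl enol ether and formylated at C3a.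
5. Ring order: cyclopentane first (conjugate addition), then the seven-membered ring (ene).

## Route

**Step 1**
Reactants: 1 (4-bromo-2-methylbut-1-ene), 2 (Mg)
Product: 3 (3-methylbut-3-en-1-yl)magnesium bromide
Conditions: Mg turnings, I2 (cat.), THF, 40 °C
Reagents that add atoms: magnesium, [Mg]
Why: Standard Grignard formation; the unactivated 1,1-disubstituted alkene survives.

**Step 2**
Reactants: 3, 4 (3-methylcyclopent-2-en-1-one), 5 (TMSCl)
Product: 6, (3S)-trimethyl{[3-methyl-3-(3-methylbut-3-en-1-yl)cyclopent-1-en-1-yl]oxy}silane
Conditions: CuBr·SMe2 (5 mol %), Josiphos-type ligand (6 mol %), MTBE, –78 °C; then TMSCl (2 equiv), –78 °C to rt; non-aqueous pentane work-up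
Reagents that add atoms: chlorotrimethylsilane, C[Si](C)(C)Cl (3 is listed as a reactant)
Why: Cu-catalysed asymmetric conjugate addition of a Grignard to a β,β-disubstituted cyclic enone builds the all-carbon quaternary centre C8a, with the ligand controlling the face. The resulting enolate sits regiospecifically at C3a, and TMSCl traps it as the silyl enol ether.

**Step 3**
Reactants: 6, 7 (trimethyl orthoformate)
Product: 8, (2S,3S)-2-(dimethoxymethyl)-3-methyl-3-(3-methylbut-3-en-1-yl)cyclopentan-1-one
Conditions: HC(OMe)3 (1.5 equiv), TMSOTf (10 mol %), CH2Cl2, –78 to –30 °C; Et3N quench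
Reagents that add atoms: trimethyl orthoformate, COC(OC)OC
Why: Mukaiyama/Noyori-type addition of a silyl enol ether to the dimethoxycarbenium ion formylates only at C3a. The electrophile approaches cis to the methyl and trans to the longer homoprenyl chain, and the epimerisable α-centre equilibrates (DBU if needed) toward this trans isomer. The dr is modest, and the diastereomers are separated by chromatography.

**Step 4**
Reactants: 8, 9 (iPrMgCl)
Product: 10, (1R,2R,3S)-2-(dimethoxymethyl)-3-methyl-3-(3-methylbut-3-en-1-yl)-1-(propan-2-yl)cyclopentan-1-ol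
Conditions: CeCl3 (1.5 equiv), iPrMgCl·LiCl (1.5 equiv), THF, –78 to –40 °C
Reagents that add atoms: isopropylmagnesium chloride, CC(C)[Mg]Cl
Why: Organocerium addition (Knochel/Imamoto type) avoids enolisation and β-hydride reduction of the hindered ketone. Both the acetal and the angular methyl sit on the top face, so iPr adds from the bottom. This puts OH cis to C4 and iPr cis to H3a, as in the target.

**Step 5**
Reactants: 10, 11 (water)
Product: 12, (1R,2R,5S)-2-hydroxy-5-methyl-5-(3-methylbut-3-en-1-yl)-2-(propan-2-yl)cyclopentane-1-carbaldehyde
Conditions: PPTS (0.3 equiv), acetone/H2O 10:1, 55 °C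
Reagents that add atoms: water, O
Why: Mild acetal hydrolysis leaves the tertiary alcohol and the alkene intact. The C3a stereocentre is not touched, but retro-aldol and epimerisation must be watched.

**Step 6**
Reactants: 12
Product: 13, (3R,3aS,4R,8aR)-6,8a-dimethyl-3-(propan-2-yl)-1,2,3,3a,4,5,8,8a-octahydroazulene-3,4-diol (4-epi-jaeschkeanadiol)
Conditions: Me2AlCl (2.5 equiv), CH2Cl2, –78 to –20 °C; aqueous Rochelle salt work-up
Reagents that add atoms: none
Why: Proposed new method: a type III intramolecular carbonyl-ene/Prins closure to a seven-membered ring. The first equivalent of Me2AlCl deprotonates the tertiary OH, and the Al-alkoxide chelates the cis C4 aldehyde (six-membered chelate). The second equivalent activates the carbonyl, the terminal CH2 of the 1,1-disubstituted alkene attacks C4, and loss of an H from C7 gives the endocyclic trisubstituted C6=C7 olefin (ring-constrained, hence Z). The trans-fusion is preset by the C3a aldehyde being trans to the chain, and chelation holds O4 syn to O3, giving the 4R epimer. The closest known reaction is Snider-type Me2AlCl-promoted intramolecular carbonyl-ene cyclisation forming five- and six-membered rings.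

**Step 7**
Reactants: 13, 14 (4-acetoxybenzoic acid)
Product: 15, 4-acetoxybenzoate ester of (3R,3aS,4S,8aR)-jaeschkeanadiol
Conditions: PPh3, DIAD, THF/toluene, 0 °C to rt
Reagents that add atoms: 4-acetoxybenzoic acid, CC(=O)Oc1ccc(cc1)C(O)=O
Why: Mitsunobu esterification (SN2) inverts the secondary C4 carbinol from R to S and installs the protected aroyl group in one step. The tertiary alcohol is inert under these conditions.

**Step 8**
Reactants: 15
Product: 16, ferutinine
Conditions: N2H4·AcOH (1.2 equiv), DMF, rt
Reagents that add atoms: none
Why: Chemoselective aryl-acetate cleavage (aminolysis/hydrazinolysis). The hindered secondary aroyl ester, the tertiary alcohol and the alkene are untouched.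

## Compound list
1 | 4-bromo-2-methylbut-1-ene | C=C(C)CCBr | starting material
2 | magnesium | [Mg] | reagent
3 | (3-methylbut-3-en-1-yl)magnesium bromide | C=C(C)CC[Mg]Br | intermediate
4 | 3-methylcyclopent-2-en-1-one | CC1=CC(=O)CC1 | starting material
5 | chlorotrimethylsilane | C[Si](C)(C)Cl | reagent
6 | (3S)-trimethyl{[3-methyl-3-(3-methylbut-3-en-1-yl)cyclopent-1-en-1-yl]oxy}silane | C=C(C)CC[C@@]1(C)CCC(O[Si](C)(C)C)=C1 | intermediate
7 | trimethyl orthoformate | COC(OC)OC | reagent
8 | (2S,3S)-2-(dimethoxymethyl)-3-methyl-3-(3-methylbut-3-en-1-yl)cyclopentan-1-one | COC(OC)[C@H]1C(=O)CC[C@]1(C)CCC(C)=C | intermediate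
9 | isopropylmagnesium chloride | CC(C)[Mg]Cl | reagent
10 | (1R,2R,3S)-2-(dimethoxymethyl)-3-methyl-3-(3-methylbut-3-en-1-yl)-1-(propan-2-yl)cyclopentan-1-ol | COC(OC)[C@H]1[C@](O)(C(C)C)CC[C@]1(C)CCC(C)=C | intermediate
11 | water | O | reagent
12 | (1R,2R,5S)-2-hydroxy-5-methyl-5-(3-methylbut-3-en-1-yl)-2-(propan-2-yl)cyclopentane-1-carbaldehyde | O=C[C@H]1[C@](O)(C(C)C)CC[C@]1(C)CCC(C)=C | intermediate
13 | (3R,3aS,4R,8aR)-4-epi-jaeschkeanadiol | CC1=CC[C@@]2(C)CC[C@@](O)(C(C)C)[C@@H]2[C@H](O)C1 | intermediate
14 | 4-acetoxybenzoic acid | CC(=O)Oc1ccc(cc1)C(O)=O | reagent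
15 | (3R,3aS,4S,8aR)-3-hydroxy-6,8a-dimethyl-3-(propan-2-yl)-1,2,3,3a,4,5,8,8a-octahydroazulen-4-yl 4-acetoxybenzoate | CC1=CC[C@@]2(C)CC[C@@](O)(C(C)C)[C@@H]2[C@@H](OC(=O)c2ccc(OC(C)=O)cc2)C1 | intermediate
16 | ferutinine | CC1=CC[C@@]2(C)CC[C@@](O)(C(C)C)[C@@H]2[C@@H](OC(=O)c2ccc(O)cc2)C1 | target

## Summary
Total steps: 8.
Longest linear sequence: 8 steps from 1 (7 steps from enone 4).

**Three steps most likely to fail**
1. **Step 6 (carbonyl-ene closure).** It may give the wrong alkene isomer (exocyclic or Δ5), the cis-fused bicycle, or a different C4 configuration.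
   - Fallback: change the ring-closing logic. Use allyl (rather than homoprenyl) conjugate addition, convert the C3a aldehyde by intermolecular Hosomi–Sakurai with methallyltrimethylsilane, and close the seven-membered ring by RCM (Hoveyda–Grubbs II).
2. **Step 3 (C3a formylation).** Me and CH2R on C8a give little facial bias, so the dr is modest, and the aldehyde at C3a can epimerise in steps 3–6.
   - Fallback: form the cycloheptene ring first, then set C3a by thermodynamic epimerisation α to a C3 ketone (trans ring fusion) before adding iPr.
3. **Step 2 (asymmetric conjugate addition).** The ee for 3-methylcyclopentenone with a Grignard reagent may be below 90%.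
   - Fallback: set C8a by Johnson–Claisen chirality transfer from lipase-resolved (R)-3-methylcyclopent-2-en-1-ol. Then hydroborate/oxidise to the 3,3-disubstituted cyclopentanone, elaborate the ester to the homoprenyl chain, and rejoin the route at the ketone stage.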